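**Strategy.** The cyclohexene is read as a Morita–Baylis–Hillman adduct: ring C1 (carrying the acyloxymethyl carbon, taken at the aldehyde level), the C1=C2 alkene and the C6 carbinol form an α-(hydroxyalkyl)enal. Disconnection of the C1–C6 bond leads to acyclic (2E,5S)-5-ethynylhept-2-enedial, whose single stereocentre (ring C4) comes from a rhodium-catalysed conjugate alkynylation of 5,6-dihydro-2H-pyran-2-one. A proline/imidazole-catalysed intramolecular Morita–Baylis–Hillman reaction closes the only ring, sets the C6 carbinol cis to C4 and returns the enal for reduction and acylation. The ethynyl group at C4 is then joined to a homoallylic alcohol ester made from (S)-2-methylglycidol by a ruthenium-catalysed Alder-ene coupling that builds the 1,4-diene side chain.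

Key step: step 6

Remark 1: compounds 1, 2 and 12 are assumed to be purchased; 12 is used as the single (S)-enantiomer.
Remark 2: the sense of induction in step 6 is assigned by analogy with the proline/imidazole cyclisation of unsubstituted hept-2-enedial, for which D-proline is taken to give the (S)-carbinol; should the sense prove opposite, L-proline is used instead.

**Route**

Step 1
Reactants: 1 5,6-dihydro-2H-pyran-2-one; 2 ethynyltri(propan-2-yl)silane
Product: 3 (4R)-4-{[tri(propan-2-yl)silyl]ethynyl}oxan-2-one
Conditions: [Rh(OAc)(C2H4)2]2 (2.5 mol %), DTBM-SEGPHOS (6 mol %, the enantiomer that gives (R)-3), 2 (2 equiv), 1,4-dioxane, 80 °C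
Reagents that add atoms: none
Why: Rhodium-catalysed asymmetric conjugate alkynylation, in which an alkynyl complex of monovalent rhodium carrying the bulky chiral bisphosphine should add 1,4 to the s-trans-locked unsaturated lactone faster than it dimerises the hindered silylacetylene, the ligand enantiomer fixing the face of the β-carbon so that the (R)-centre (the later ring C4) is formed.

Step 2
Reactants: 3 (4R)-4-{[tri(propan-2-yl)silyl]ethynyl}oxan-2-one
Product: 4 (4R)-4-ethynyloxan-2-one
Conditions: TBAF (1.1 equiv), AcOH (1.1 equiv), THF, 0 °C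
Reagents that add atoms: none
Why: Fluoride-induced protodesilylation of the alkynylsilane, with acetic acid buffering so that the lactone stays closed; the stereocentre is not enolisable and is untouched.

Step 3
Reactants: 4 (4R)-4-ethynyloxan-2-one
Product: 5 (4R)-4-ethynyloxan-2-ol (lactol, both anomers)
Conditions: DIBAL-H (1.1 equiv), CH2Cl2, −78 °C; Rochelle salt work-up
Reagents that add atoms: none
Why: Partial reduction of a lactone to the lactol with DIBAL-H at low temperature, where the tetrahedral aluminate does not collapse and the terminal alkyne is not hydroaluminated.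

Step 4
Reactants: 5 (4R)-4-ethynyloxan-2-ol
Product: 6 (2E,5S)-5-ethynyl-7-hydroxyhept-2-enal
Conditions: Ph3P=CHCHO (1.2 equiv), PhCO2H (10 mol %), toluene, 80 °C
Reagents that add atoms: (triphenylphosphoranylidene)acetaldehyde, O=CC=P(c1ccccc1)(c1ccccc1)c1ccccc1
Why: Wittig olefination of the open-chain hydroxy aldehyde tautomer of the lactol with the formyl-stabilised ylide, which gives the E-enal and reacts with a saturated aldehyde faster than with the enal product, while in the absence of base the 7-hydroxy enal should not close by oxa-Michael addition.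

Step 5
Reactants: 6 (2E,5S)-5-ethynyl-7-hydroxyhept-2-enal
Product: 7 (2E,5S)-5-ethynylhept-2-enedial
Conditions: Dess–Martin periodinane (1.2 equiv), CH2Cl2, 0 °C to rt; used directly
Reagents that add atoms: none
Why: Dess–Martin oxidation of the primary alcohol under neutral conditions, which leaves the enal, the alkyne and the β-stereocentre alone.

Step 6
Reactants: 7 (2E,5S)-5-ethynylhept-2-enedial
Product: 9 (4S,6S)-4-ethynyl-6-hydroxycyclohex-1-ene-1-carbaldehyde, via imidazole aldol adduct 8 (not isolated)
Conditions: D-proline (20 mol %), imidazole (20 mol %), MeCN (0.05 M), 0 °C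
Reagents that add atoms: none
Why: Amine-catalysed intramolecular Morita–Baylis–Hillman reaction: D-proline converts the enal of 7 into an iminium ion, imidazole adds to its β-carbon (C3), the enamine so formed attacks the tethered C7 aldehyde to give adduct 8 (held as its proline iminium ion), and E1cB loss of imidazole with hydrolysis returns both catalysts and the enal. The closest known reaction type is the proline/imidazole cyclisation of unsubstituted hept-2-enedial to 6-hydroxycyclohex-1-ene-1-carbaldehyde. The ring closes by a 6-(enolexo)-exo-trig aldol addition of C2 onto C7, the only six-ring aldol open to 7, because a direct aldol of the C6 enamine onto the enal carbonyl would have to enclose the E-alkene in a six-membered ring. The new carbinol centre is controlled by the catalyst, whose carboxylic acid delivers the aldehyde in a hydrogen-bonded chair-like transition state, and by the C5 stereocentre, whose ethynyl group sits equatorial in that chair so that the hydroxyl develops equatorial and cis-1,3 to it. The step needs chemoselectivity for ring closure over intermolecular aldol reaction and cis diastereoselectivity; dilution and the faster iminium activation of the enal are expected to secure the former, and the reinforcing catalyst and substrate preferences, backed by the thermodynamic preference for the diequatorial isomer should the aldol be reversible, the latter.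

Step 7
Reactants: 9 (4S,6S)-4-ethynyl-6-hydroxycyclohex-1-ene-1-carbaldehyde
Product: 10 (1S,5S)-5-ethynyl-2-(hydroxymethyl)cyclohex-2-en-1-ol
Conditions: NaBH4 (1 equiv), CeCl3·7H2O (1 equiv), MeOH, −40 °C
Reagents that add atoms: none
Why: Luche reduction, in which cerium-activated 1,2-hydride delivery to the enal carbonyl gives the primary allylic alcohol without conjugate reduction and without touching the carbinol or the alkyne.

Step 8
Reactants: 10 (1S,5S)-5-ethynyl-2-(hydroxymethyl)cyclohex-2-en-1-ol
Product: 11 [(4S,6S)-4-ethynyl-6-hydroxycyclohex-1-en-1-yl]methyl 2-methylpropanoate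
Conditions: iPrCOCl (1.05 equiv), 2,4,6-collidine (2 equiv), CH2Cl2, −78 to −40 °C
Reagents that add atoms: 2-methylpropanoyl chloride, CC(C)C(Cl)=O
Why: Kinetically selective acylation of the unhindered primary allylic hydroxyl over the secondary ring hydroxyl with one equivalent of acid chloride and a hindered pyridine base at low temperature.

Step 9
Reactants: 12 (S)-2-methylglycidol [(2S)-(2-methyloxiran-2-yl)methanol]
Product: 13 (2R)-2-methylpent-4-ene-1,2-diol
Conditions: CH2=CHMgBr (3 equiv), CuI (10 mol %), THF, −40 to 0 °C; aq NH4Cl
Reagents that add atoms: vinylmagnesium bromide, C=C[Mg]Br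
Why: Copper-catalysed SN2 opening of the 2,2-disubstituted epoxide by the vinyl Grignard reagent at the unsubstituted CH2 carbon, which leaves the quaternary stereocentre untouched (a Payne shift of the alkoxide is degenerate and returns the same enantiomer), so that the (R)-diol results.

Step 10
Reactants: 13 (2R)-2-methylpent-4-ene-1,2-diol
Product: 14 (2R)-2-hydroxy-2-methylpent-4-en-1-yl 2-methylpropanoate
Conditions: iPrCOCl (1.1 equiv), pyridine (2 equiv), CH2Cl2, 0 °C
Reagents that add atoms: 2-methylpropanoyl chloride, CC(C)C(Cl)=O
Why: Selective esterification of the primary hydroxyl, the tertiary hydroxyl being inert to an acid chloride and pyridine at this temperature.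

Step 11
Reactants: 11 [(4S,6S)-4-ethynyl-6-hydroxycyclohex-1-en-1-yl]methyl 2-methylpropanoate; 14 (2R)-2-hydroxy-2-methylpent-4-en-1-yl 2-methylpropanoate
Product: 15 [(4S,6S)-6-hydroxy-4-[(4E,6R)-6-hydroxy-6-methyl-7-(2-methylpropanoyloxy)hepta-1,4-dien-2-yl]cyclohex-1-en-1-yl]methyl 2-methylpropanoate (target)
Conditions: [CpRu(MeCN)3]PF6 (10 mol %), 14 (1.5 equiv), acetone, rt
Reagents that add atoms: none
Why: Ruthenium-catalysed alkene–alkyne (Alder-ene) coupling, in which oxidative cyclisation on the CpRu cation should place the new C–C bond at the internal alkyne carbon and β-hydride elimination from the allylic CH2 of 14 followed by reductive elimination gives the 1,1-disubstituted alkene and the E-alkene of the skipped diene, while the trisubstituted ring alkene, both esters and both hydroxyls are spectators and no stereocentre is touched.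

**Compound list**

1 | 5,6-dihydro-2H-pyran-2-one | O=C1C=CCCO1 | starting material
2 | ethynyltri(propan-2-yl)silane | C#C[Si](C(C)C)(C(C)C)C(C)C | starting material
3 | (4R)-4-{[tri(propan-2-yl)silyl]ethynyl}oxan-2-one | CC(C)[Si](C#C[C@@H]1CCOC(=O)C1)(C(C)C)C(C)C | intermediate
4 | (4R)-4-ethynyloxan-2-one | C#C[C@@H]1CCOC(=O)C1 | intermediate
5 | (4R)-4-ethynyloxan-2-ol (anomeric mixture) | C#C[C@@H]1CCOC(O)C1 | intermediate
6 | (2E,5S)-5-ethynyl-7-hydroxyhept-2-enal | C#C[C@H](CCO)C/C=C/C=O | intermediate
7 | (2E,5S)-5-ethynylhept-2-enedial | C#C[C@H](CC=O)C/C=C/C=O | intermediate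
8 | (4S,6S)-4-ethynyl-6-hydroxy-2-(1H-imidazol-1-yl)cyclohexane-1-carbaldehyde (drawn as the free aldehyde; C1 and C2 not defined) | C#C[C@H]1CC(n2ccnc2)C(C=O)[C@@H](O)C1 | intermediate (not isolated)
9 | (4S,6S)-4-ethynyl-6-hydroxycyclohex-1-ene-1-carbaldehyde | C#C[C@H]1CC=C(C=O)[C@@H](O)C1 | intermediate
10 | (1S,5S)-5-ethynyl-2-(hydroxymethyl)cyclohex-2-en-1-ol | C#C[C@H]1CC=C(CO)[C@@H](O)C1 | intermediate
11 | [(4S,6S)-4-ethynyl-6-hydroxycyclohex-1-en-1-yl]methyl 2-methylpropanoate | C#C[C@H]1CC=C(COC(=O)C(C)C)[C@@H](O)C1 | intermediate
12 | (S)-2-methylglycidol | C[C@]1(CO)CO1 | starting material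
13 | (2R)-2-methylpent-4-ene-1,2-diol | C[C@](O)(CO)CC=C | intermediate
14 | (2R)-2-hydroxy-2-methylpent-4-en-1-yl 2-methylpropanoate | C[C@](O)(COC(=O)C(C)C)CC=C | intermediate
15 | [(4S,6S)-6-hydroxy-4-[(4E,6R)-6-hydroxy-6-methyl-7-(2-methylpropanoyloxy)hepta-1,4-dien-2-yl]cyclohex-1-en-1-yl]methyl 2-methylpropanoate | C=C(C/C=C/[C@@](C)(O)COC(=O)C(C)C)[C@H]1CC=C(COC(=O)C(C)C)[C@@H](O)C1 | target

**Step count**

Total steps: 11. Longest linear sequence: 9 (steps 1–8, then step 11); steps 9 and 10 make the side-chain fragment.

**Steps most likely to fail**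

1. Step 6. What may go wrong: poor facial selectivity in the aldol ring closure (attack on the wrong face of the C7 aldehyde, or erosion by retro-aldol), so that the trans carbinol forms. Fallback: the ring closure is no longer asked to set the carbinol, which is set afterwards by hydride delivery to an enone. The fallback sets out from 7 and comes back at 11.
   - The cyclisation is run as in step 6 and the mixture of 9 and its epimer (4S,6R)-4-ethynyl-6-hydroxycyclohex-1-ene-1-carbaldehyde F1 is carried on.
   - Steps 7 and 8 on this mixture give, beside 10 and 11, (1R,5S)-5-ethynyl-2-(hydroxymethyl)cyclohex-2-en-1-ol F2 and then [(4S,6R)-4-ethynyl-6-hydroxycyclohex-1-en-1-yl]methyl 2-methylpropanoate F3.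
   - Dess–Martin oxidation of the mixture of 11 and F3 converges on [(4S)-4-ethynyl-6-oxocyclohex-1-en-1-yl]methyl 2-methylpropanoate F4.
   - Luche reduction of F4 (NaBH4, CeCl3·7H2O, MeOH, −78 °C) should deliver hydride axially to the half-chair with equatorial ethynyl, as in the reduction of carvone to cis-carveol, giving the cis alcohol 11.

2. Step 11. What may go wrong: C–C bond formation at the terminal alkyne carbon (linear instead of branched regiochemistry), or loss of the alkyne by oligomerisation on ruthenium. Fallback: the branched connectivity is fixed first by carbometalation and the E-alkene is made by cross-metathesis. The fallback sets out from 11 and comes back at 15.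
   - Markovnikov allylindation of 11 (allylindium sesquibromide from allyl bromide and indium, THF, 70 °C) gives [(4S,6S)-6-hydroxy-4-(penta-1,4-dien-2-yl)cyclohex-1-en-1-yl]methyl 2-methylpropanoate F5.
   - The metathesis partner (2R)-2-hydroxy-2-methylbut-3-en-1-yl 2-methylpropanoate F6 is made by primary acylation (iPrCOCl, pyridine) of (2R)-2-methylbut-3-ene-1,2-diol F7.
   - F7 is prepared from racemic 2-methyl-2-vinyloxirane by dynamic kinetic asymmetric addition of an oxygen nucleophile under zerovalent palladium catalysis (Pd2(dba)3·CHCl3, chiral diphosphine ligand, Et3B).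
   - Cross-metathesis of the monosubstituted alkene of F5 with F6 (second-generation Hoveyda–Grubbs catalyst, CH2Cl2, 40 °C) gives 15; the 1,1-disubstituted and trisubstituted alkenes should stay out of the reaction.

3. Step 1. What may go wrong: slow 1,4-addition to the lactone with competing alkyne dimerisation, or insufficient facial discrimination. Fallback: the alkynylation is moved to an acyclic enal, the substrate class for which it is most secure, and the second arm is carried as a silyl ether. The fallback sets out from 2 and comes back at 6, so that steps 2–4, including the lactol olefination, are bypassed.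
   - (2E)-5-[(tert-butyldimethylsilyl)oxy]pent-2-enal F8 is made from purchased 3-[(tert-butyldimethylsilyl)oxy]propanal and Ph3P=CHCHO.
   - The rhodium catalysis of step 1 adds 2 to F8 to give (3R)-5-[(tert-butyldimethylsilyl)oxy]-3-{[tri(propan-2-yl)silyl]ethynyl}pentanal F9.
   - Wittig reaction of F9 with Ph3P=CHCHO gives (2E,5S)-7-[(tert-butyldimethylsilyl)oxy]-5-{[tri(propan-2-yl)silyl]ethynyl}hept-2-enal F10.
   - TBAF buffered with AcOH (THF, 0 °C) removes both silyl groups from F10 and gives 6.

**Further compounds**

F1 | step 6 | (4S,6R)-4-ethynyl-6-hydroxycyclohex-1-ene-1-carbaldehyde | C#C[C@H]1CC=C(C=O)[C@H](O)C1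
F2 | step 6 | (1R,5S)-5-ethynyl-2-(hydroxymethyl)cyclohex-2-en-1-ol | C#C[C@H]1CC=C(CO)[C@H](O)C1
F3 | step 6 | [(4S,6R)-4-ethynyl-6-hydroxycyclohex-1-en-1-yl]methyl 2-methylpropanoate | C#C[C@H]1CC=C(COC(=O)C(C)C)[C@H](O)C1
F4 | step 6 | [(4S)-4-ethynyl-6-oxocyclohex-1-en-1-yl]methyl 2-methylpropanoate | C#C[C@H]1CC=C(COC(=O)C(C)C)C(=O)C1
F5 | step 11 | [(4S,6S)-6-hydroxy-4-(penta-1,4-dien-2-yl)cyclohex-1-en-1-yl]methyl 2-methylpropanoate | C=CCC(=C)[C@H]1CC=C(COC(=O)C(C)C)[C@@H](O)C1
F6 | step 11 | (2R)-2-hydroxy-2-methylbut-3-en-1-yl 2-methylpropanoate | C=C[C@@](C)(O)COC(=O)C(C)C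
F7 | step 11 | (2R)-2-methylbut-3-ene-1,2-diol | C=C[C@@](C)(O)CO
F8 | step 1 | (2E)-5-[(tert-butyldimethylsilyl)oxy]pent-2-enal | CC(C)(C)[Si](C)(C)OCC/C=C/C=O
F9 | step 1 | (3R)-5-[(tert-butyldimethylsilyl)oxy]-3-{[tri(propan-2-yl)silyl]ethynyl}pentanal | CC(C)[Si](C#C[C@H](CCO[Si](C)(C)C(C)(C)C)CC=O)(C(C)C)C(C)C
F10 | step 1 | (2E,5S)-7-[(tert-butyldimethylsilyl)oxy]-5-{[tri(propan-2-yl)silyl]ethynyl}hept-2-enal | CC(C)[Si](C#C[C@H](CCO[Si](C)(C)C(C)(C)C)C/C=C/C=O)(C(C)C)C(C)C
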